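## Retrosynthetic overview

1. The target is disconnected last at both rings: the ten-membered carbocycle at C6–C7 (the bond closed in germacrane biosynthesis) and then the γ-lactone at O6–C12. Both form in one flask from an open-chain bromo ester aldehyde that already carries the epoxy ester on O8 and the free 9-OH (carbocycle first, lactone second).
2. The open chain comes from a terminal vinyl compound by cross-metathesis with methyl 2-(bromomethyl)acrylate (C11–C13) and oxidation of the C6 alcohol.
3. The vinyl compound comes from a (Z)-enal and a γ-acyloxyallyl chloride: one catalytic asymmetric syn-acyloxyallylation forms C8–C9, sets C8 and C9, and places the acyl group on O8 only.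
4. The (Z)-enal comes from geranyl acetate (chain cleavage, Z-selective iodo-olefination, formylation). The allyl chloride comes from angelic acid (Sharpless epoxidation, oxidation) and acrolein.

Locants C1–C15 in the text are germacrane locants (C6/C7 ring fusion, C8 ester carbon, C9 carbinol, C11–C13 acrylate unit).

Assumption: the sense of induction of the chromium–salen catalyst in step 8 is taken by analogy with the reported pivalate reagent; if the first run shows the opposite sense, the ligand antipode is used.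

## Route

Step 1
Reactants: 1 geranyl acetate
Product: 3 (2E)-3-methyl-6-oxohex-2-en-1-yl acetate, via epoxide 2 (not isolated)
Conditions: mCPBA, CH2Cl2, 0 °C; then H5IO6, THF/H2O, 0 °C to rt
Reagents that add atoms: 3-chloroperoxybenzoic acid (mCPBA), O=C(OO)c1cccc(Cl)c1
Why: Prilezhaev epoxidation picks the electron-rich 6,7-olefin because the 2,3-olefin is deactivated by the allylic acetate, and periodic acid then hydrolyses and cleaves the epoxide (glycol cleavage) to the aldehyde and acetone; no stereocentre is formed and the 2E olefin is untouched.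

Step 2
Reactants: 3 (2E)-3-methyl-6-oxohex-2-en-1-yl acetate; 4 ethyltriphenylphosphonium iodide
Product: 6 (2E,6Z)-7-iodo-3-methylocta-2,6-dien-1-ol, via iodo acetate 5 (not isolated)
Conditions: 4, n-BuLi, THF, 0 °C; I2, −78 °C; NaN(SiMe3)2, −78 to −20 °C; 3, −78 °C to rt; then K2CO3 (cat.), MeOH, rt
Reagents that add atoms: iodine, II
Why: Stork–Zhao-type Wittig olefination with the α-iodo ylide made in the flask gives the (Z)-2-iodoalkene under kinetic low-temperature control, which fixes the later C1=C10 geometry, and carbonate-catalysed transesterification then frees the C6 alcohol so that no base-labile ester has to be removed late.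

Step 3
Reactants: 6 (2E,6Z)-7-iodo-3-methylocta-2,6-dien-1-ol
Product: 8 (2Z,6E)-8-hydroxy-2,6-dimethylocta-2,6-dienal, via vinyllithium 7 (not isolated)
Conditions: t-BuLi (3.2 equiv), Et2O, −78 °C; DMF, −78 to 0 °C; aq NH4Cl
Reagents that add atoms: N,N-dimethylformamide, CN(C)C=O
Why: Iodine–lithium exchange on a vinyl iodide is fast at −78 °C and proceeds with retention of olefin geometry, and formylation of the vinyllithium with DMF (Bouveault reaction) gives the (Z)-2-methyl enal after hydrolysis; the first equivalent of t-BuLi only deprotonates the alcohol.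

Step 4
Reactants: 9 angelic acid
Product: 10 (2Z)-2-methylbut-2-en-1-ol
Conditions: LiAlH4, Et2O, 0 °C
Reagents that add atoms: none
Why: Hydride reduction of the carboxylic acid with LiAlH4 gives the allylic alcohol without touching the trisubstituted olefin, whose Z geometry is kept.

Step 5
Reactants: 10 (2Z)-2-methylbut-2-en-1-ol
Product: 11 [(2R,3S)-2,3-dimethyloxiran-2-yl]methanol
Conditions: Ti(OiPr)4 (10 mol%), D-(−)-diethyl tartrate (12 mol%), t-BuOOH, 4 Å molecular sieves, CH2Cl2, −20 °C
Reagents that add atoms: tert-butyl hydroperoxide, CC(C)(C)OO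
Why: Sharpless asymmetric epoxidation delivers oxygen to one face of the allylic alcohol, D-(−)-tartrate giving the (2R,3S) epoxide (by analogy with L-(+)-tartrate giving (2S,3S)-epoxygeraniol), and the Z olefin fixes the C3 methyl cis to the hydroxymethyl group.

Step 6
Reactants: 11 [(2R,3S)-2,3-dimethyloxiran-2-yl]methanol
Product: 12 (2S,3S)-2,3-dimethyloxirane-2-carboxylic acid
Conditions: TEMPO (10 mol%), PhI(OAc)2 (2.2 equiv), MeCN/H2O 1:1, rt
Reagents that add atoms: water, O
Why: TEMPO-catalysed oxidation with PhI(OAc)2 in aqueous acetonitrile takes the primary alcohol through the aldehyde hydrate to the acid under near-neutral conditions that leave the epoxide and both stereocentres untouched (the C2 descriptor changes from R to S only because the priorities change).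

Step 7
Reactants: 12 (2S,3S)-2,3-dimethyloxirane-2-carboxylic acid; 13 acrolein
Product: 15 3-chloroprop-1-en-1-yl (2S,3S)-2,3-dimethyloxirane-2-carboxylate (E/Z mixture), via acid chloride 14 (not isolated)
Conditions: 1-chloro-N,N,2-trimethylprop-1-en-1-amine, CH2Cl2, 0 °C; then 13, ZnCl2 (2 mol%), −20 °C
Reagents that add atoms: 1-chloro-N,N,2-trimethylprop-1-en-1-amine, CC(C)=C(Cl)N(C)C
Why: The α-chloroenamine (Ghosez reagent) turns the acid into its chloride without liberating HCl, and ZnCl2-catalysed conjugate 1,4-addition of the acyl chloride to acrolein gives the 3-chloropropenyl ester, the known type of precursor for γ-acyloxyallyl metal reagents; the olefin geometry is irrelevant because the allylchromium equilibrates.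

Step 8
Reactants: 8 (2Z,6E)-8-hydroxy-2,6-dimethylocta-2,6-dienal; 15 3-chloroprop-1-en-1-yl (2S,3S)-2,3-dimethyloxirane-2-carboxylate
Product: 17 (3R,4R,5Z,9E)-4,11-dihydroxy-5,9-dimethylundeca-1,5,9-trien-3-yl (2S,3S)-2,3-dimethyloxirane-2-carboxylate, via bis-silyl ether 16 (not isolated)
Conditions: 8, Me3SiCl (2.5 equiv), Et3N (1.5 equiv), MeCN; CrCl3 (10 mol%), (S,S)-N,N'-bis(3,5-di-tert-butylsalicylidene)cyclohexane-1,2-diamine (10 mol%), Mn powder (3 equiv), 15, rt; then 1 M HCl, THF, 0 °C
Reagents that add atoms: none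
Why: Catalytic enantioselective Nozaki–Hiyama–Kishi-type α-acyloxyallylation (precedent: 3-chloropropenyl pivalate with a trivalent-chromium salen catalyst turned over by Mn/Me3SiCl): the allylchromium adds through its oxygen-bearing γ-carbon to the Si face of the aldehyde in a closed transition state that gives the syn product, so C9 (R) and C8 (R) are set together and the epoxy ester arrives on O8 while O9 stays free; the α-quaternary acyl group resists 1,2-migration like pivalate, and minor stereoisomers are diastereomers separable by chromatography.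

Step 9
Reactants: 17 (3R,4R,5Z,9E)-4,11-dihydroxy-5,9-dimethylundeca-1,5,9-trien-3-yl (2S,3S)-2,3-dimethyloxirane-2-carboxylate; 18 methyl 2-(bromomethyl)prop-2-enoate
Product: 19 methyl (2Z,4R,5R,6Z,10E)-2-(bromomethyl)-4-{[(2S,3S)-2,3-dimethyloxirane-2-carbonyl]oxy}-5,12-dihydroxy-6,10-dimethyldodeca-2,6,10-trienoate
Conditions: second-generation Hoveyda–Grubbs catalyst (C31H38Cl2N2ORu, 10 mol%), 18 (5 equiv), CH2Cl2, 40 °C
Reagents that add atoms: none
Why: Olefin cross-metathesis between the only monosubstituted olefin of 17 and the 1,1-disubstituted acrylate (the trisubstituted olefins are inert) gives the trisubstituted enoate with the chain trans to the ester and cis to CH2Br (2Z), as known for methacrylates and α-methylene lactones; no stereocentre is touched.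

Step 10
Reactants: 19 methyl (2Z,4R,5R,6Z,10E)-2-(bromomethyl)-4-{[(2S,3S)-2,3-dimethyloxirane-2-carbonyl]oxy}-5,12-dihydroxy-6,10-dimethyldodeca-2,6,10-trienoate
Product: 20 methyl (2Z,4R,5R,6Z,10E)-2-(bromomethyl)-4-{[(2S,3S)-2,3-dimethyloxirane-2-carbonyl]oxy}-5-hydroxy-6,10-dimethyl-12-oxododeca-2,6,10-trienoate
Conditions: TEMPO (10 mol%), PhI(OAc)2 (1.1 equiv), CH2Cl2, rt
Reagents that add atoms: none
Why: Oxoammonium (TEMPO) oxidation is selective for the primary allylic alcohol over the hindered secondary one and leaves the allylic bromide, the epoxide and the olefin geometries untouched.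

Step 11
Reactants: 20 methyl (2Z,4R,5R,6Z,10E)-2-(bromomethyl)-4-{[(2S,3S)-2,3-dimethyloxirane-2-carbonyl]oxy}-5-hydroxy-6,10-dimethyl-12-oxododeca-2,6,10-trienoate
Product: 23 CNP0318223.3 [(3aS,4R,5R,6Z,10E,11aS)-5-hydroxy-6,10-dimethyl-3-methylidene-2-oxo-3a,4,5,8,9,11a-hexahydrocyclodeca[b]furan-4-yl (2S,3S)-2,3-dimethyloxirane-2-carboxylate], via allylindium 21 (not isolated), via hydroxy ester 22 (not isolated)
Conditions: In powder (2.5 equiv), THF/H2O 3:1, slow addition of 20 to 0.003 M, 25–40 °C, 12 h
Reagents that add atoms: none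
Why: Intramolecular indium-mediated Barbier 2-(alkoxycarbonyl)allylation followed by spontaneous lactonisation: the allylindium attacks the enal through C7 in a Zimmerman–Traxler chair with the Z-allyl substituent (C8) axial and the enal residue equatorial, giving the 6,7-syn adduct and hence the cis-fused lactone, while allylic 1,3-strain holds H8 in the allyl plane so that the C8–O bond is anti to the forming bond and the tether (C9) spans the attacked face, which sets 7S and 6S from 8R; high dilution favours ring closure, and the C6 alkoxide closes the five-membered lactone on the methyl ester with loss of methanol.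

## Compound list

1 | geranyl acetate, (2E)-3,7-dimethylocta-2,6-dien-1-yl acetate | CC(C)=CCC/C(C)=C/COC(C)=O | starting material
2 | (2E)-5-(3,3-dimethyloxiran-2-yl)-3-methylpent-2-en-1-yl acetate (racemic epoxide) | CC1(C)OC1CC/C(C)=C/COC(C)=O | intermediate (not isolated)
3 | (2E)-3-methyl-6-oxohex-2-en-1-yl acetate | O=CCC/C(C)=C/COC(C)=O | intermediate
4 | ethyltriphenylphosphonium iodide | CC[P+](c1ccccc1)(c1ccccc1)c1ccccc1.[I-] | starting material
5 | (2E,6Z)-7-iodo-3-methylocta-2,6-dien-1-yl acetate | C/C(I)=C/CC/C(C)=C/COC(C)=O | intermediate (not isolated)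
6 | (2E,6Z)-7-iodo-3-methylocta-2,6-dien-1-ol | C/C(I)=C/CC/C(C)=C/CO | intermediate
7 | lithium (2E,6E)-7-lithio-3-methylocta-2,6-dien-1-olate | C/C([Li])=C/CC/C(C)=C/CO[Li] | intermediate (not isolated)
8 | (2Z,6E)-8-hydroxy-2,6-dimethylocta-2,6-dienal | C/C(C=O)=C/CC/C(C)=C/CO | intermediate
9 | angelic acid, (2Z)-2-methylbut-2-enoic acid | C/C=C(/C)C(=O)O | starting material
10 | (2Z)-2-methylbut-2-en-1-ol | C/C=C(/C)CO | intermediate
11 | [(2R,3S)-2,3-dimethyloxiran-2-yl]methanol | OC[C@@]1(C)O[C@H]1C | intermediate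
12 | (2S,3S)-2,3-dimethyloxirane-2-carboxylic acid | OC(=O)[C@@]1(C)O[C@H]1C | intermediate
13 | acrolein, prop-2-enal | C=CC=O | starting material
14 | (2S,3S)-2,3-dimethyloxirane-2-carbonyl chloride | ClC(=O)[C@@]1(C)O[C@H]1C | intermediate (not isolated)
15 | 3-chloroprop-1-en-1-yl (2S,3S)-2,3-dimethyloxirane-2-carboxylate (E/Z mixture) | ClCC=COC(=O)[C@@]1(C)O[C@H]1C | intermediate
16 | (3R,4R,5Z,9E)-5,9-dimethyl-4,11-bis(trimethylsilyloxy)undeca-1,5,9-trien-3-yl (2S,3S)-2,3-dimethyloxirane-2-carboxylate | C[Si](C)(C)OC/C=C(\C)CC/C=C(/C)[C@@H](O[Si](C)(C)C)[C@H](OC(=O)[C@@]1(C)O[C@H]1C)C=C | intermediate (not isolated)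
17 | (3R,4R,5Z,9E)-4,11-dihydroxy-5,9-dimethylundeca-1,5,9-trien-3-yl (2S,3S)-2,3-dimethyloxirane-2-carboxylate | OC/C=C(\C)CC/C=C(/C)[C@@H](O)[C@H](OC(=O)[C@@]1(C)O[C@H]1C)C=C | intermediate
18 | methyl 2-(bromomethyl)prop-2-enoate | C=C(CBr)C(=O)OC | starting material
19 | methyl (2Z,4R,5R,6Z,10E)-2-(bromomethyl)-4-{[(2S,3S)-2,3-dimethyloxirane-2-carbonyl]oxy}-5,12-dihydroxy-6,10-dimethyldodeca-2,6,10-trienoate | OC/C=C(\C)CC/C=C(/C)[C@@H](O)[C@H](OC(=O)[C@@]1(C)O[C@H]1C)/C=C(\CBr)C(=O)OC | intermediate
20 | methyl (2Z,4R,5R,6Z,10E)-2-(bromomethyl)-4-{[(2S,3S)-2,3-dimethyloxirane-2-carbonyl]oxy}-5-hydroxy-6,10-dimethyl-12-oxododeca-2,6,10-trienoate | O=C/C=C(\C)CC/C=C(/C)[C@@H](O)[C@H](OC(=O)[C@@]1(C)O[C@H]1C)/C=C(\CBr)C(=O)OC | intermediate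
21 | allylindium from 20 (CH2InBr2 in place of CH2Br, otherwise as 20) | O=C/C=C(\C)CC/C=C(/C)[C@@H](O)[C@H](OC(=O)[C@@]1(C)O[C@H]1C)/C=C(\C[In](Br)Br)C(=O)OC | intermediate (not isolated)
22 | methyl 2-[(1S,2S,3E,7Z,9R,10R)-10-{[(2S,3S)-2,3-dimethyloxirane-2-carbonyl]oxy}-2,9-dihydroxy-4,8-dimethylcyclodeca-3,7-dien-1-yl]prop-2-enoate | C=C(C(=O)OC)[C@H]1[C@@H](O)/C=C(\C)CC/C=C(/C)[C@@H](O)[C@@H]1OC(=O)[C@@]2(C)O[C@H]2C | intermediate (not isolated)
23 | CNP0318223.3, (3aS,4R,5R,6Z,10E,11aS)-5-hydroxy-6,10-dimethyl-3-methylidene-2-oxo-3a,4,5,8,9,11a-hexahydrocyclodeca[b]furan-4-yl (2S,3S)-2,3-dimethyloxirane-2-carboxylate | C=C1C(=O)O[C@H]2/C=C(\C)CC/C=C(/C)[C@@H](O)[C@H](OC(=O)[C@@]3(C)O[C@H]3C)[C@@H]12 | target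

## Step count and risks

Total step count: 11. Longest linear sequence: 8 steps (angelic acid 9 through steps 4, 5, 6, 7, 8, 9, 10, 11); the geranyl acetate branch is 7 steps (1, 2, 3, 8, 9, 10, 11).

The three steps most likely to fail:

Step 8 (one-step syn-acyloxyallylation). The reagent carries an ester not yet tried in this reaction, the acceptor is a (Z)-enal, and the epoxide must survive Me3SiCl and chloride. The fallback sets out from 8 and splits the task into a C–C and then a C–O bond formation. Chiral-phosphoric-acid-catalysed propargylation of 8 with allenylboronic acid pinacol ester gives the homopropargylic alcohol (4S,5Z,9E)-5,9-dimethylundeca-5,9-dien-1-yne-4,11-diol F1. Rhodium-catalysed redox-neutral coupling of the terminal alkyne of F1 with acid 12 ([Rh(cod)Cl]2 with a DIOP-type diphosphine; alkyne to allene to π-allyl rhodium, carboxylate attack at the internal terminus under ligand control) then gives the branched allylic ester and comes back to the route at 17.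

Step 9 (cross-metathesis of an allylic-ester olefin with a bromide-bearing 1,1-disubstituted acrylate). The fallback sets out from 17, gives up the bromide-bearing partner and brings bromine in last. TEMPO/PhI(OAc)2 oxidation of 17 first gives the aldehyde (3R,4R,5Z,9E)-4-hydroxy-5,9-dimethyl-11-oxoundeca-1,5,9-trien-3-yl (2S,3S)-2,3-dimethyloxirane-2-carboxylate F2. Cross-metathesis of F2 with methyl 2-(hydroxymethyl)acrylate (same ruthenium catalyst) gives methyl (2E,4R,5R,6Z,10E)-4-{[(2S,3S)-2,3-dimethyloxirane-2-carbonyl]oxy}-5-hydroxy-2-(hydroxymethyl)-6,10-dimethyl-12-oxododeca-2,6,10-trienoate F3, in which the only primary alcohol is the new allylic one. Appel bromination (CBr4, PPh3, −30 °C) of that primary alcohol, the hindered secondary C9 alcohol being left alone, comes back to the route at 20.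

Step 11 (ring closure). The risks are 1,4-elimination of the C8 carboxylate from the allylindium, intermolecular allylation, and the wrong face at C7. The fallback sets out from 20 and replaces the reducing metal by boron. Borylation of the allylic bromide with B2pin2 and zerovalent palladium (Pd2(dba)3, no base) gives the allylboronate methyl (2E,4R,5R,6Z,10E)-4-{[(2S,3S)-2,3-dimethyloxirane-2-carbonyl]oxy}-5-hydroxy-6,10-dimethyl-12-oxo-2-[(4,4,5,5-tetramethyl-1,3,2-dioxaborolan-2-yl)methyl]dodeca-2,6,10-trienoate F4. On warming in dilute toluene, F4 adds to the enal through a closed six-membered allylboration transition state (same axial C8 and equatorial enal arrangement, no carbanion character and so no elimination). This comes back to the route at 22, which lactonises to 23.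

## Further compounds

F1 | step 8 | (4S,5Z,9E)-5,9-dimethylundeca-5,9-dien-1-yne-4,11-diol | OC/C=C(\C)CC/C=C(/C)[C@@H](O)CC#C
F2 | step 9 | (3R,4R,5Z,9E)-4-hydroxy-5,9-dimethyl-11-oxoundeca-1,5,9-trien-3-yl (2S,3S)-2,3-dimethyloxirane-2-carboxylate | O=C/C=C(\C)CC/C=C(/C)[C@@H](O)[C@H](OC(=O)[C@@]1(C)O[C@H]1C)C=C
F3 | step 9 | methyl (2E,4R,5R,6Z,10E)-4-{[(2S,3S)-2,3-dimethyloxirane-2-carbonyl]oxy}-5-hydroxy-2-(hydroxymethyl)-6,10-dimethyl-12-oxododeca-2,6,10-trienoate | O=C/C=C(\C)CC/C=C(/C)[C@@H](O)[C@H](OC(=O)[C@@]1(C)O[C@H]1C)/C=C(\CO)C(=O)OC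
F4 | step 11 | methyl (2E,4R,5R,6Z,10E)-4-{[(2S,3S)-2,3-dimethyloxirane-2-carbonyl]oxy}-5-hydroxy-6,10-dimethyl-12-oxo-2-[(4,4,5,5-tetramethyl-1,3,2-dioxaborolan-2-yl)methyl]dodeca-2,6,10-trienoate | O=C/C=C(\C)CC/C=C(/C)[C@@H](O)[C@H](OC(=O)[C@@]1(C)O[C@H]1C)/C=C(\CB2OC(C)(C)C(C)(C)O2)C(=O)OC
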